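**Plan**

- Retrosynthetic cuts: first the C12 ester and the C11=C13 methylene (back to a 2-hydroxyethyl arm on C7), then the two acyl C–O bonds, then C4–C15 (methyl cross-coupling on a C4 enol triflate), and last C9–C10 and C5–C6, the two ring-B bonds of a quinone Diels–Alder adduct.
- Enabling feature: ring A carries oxygen on C3, a one-carbon branch on C4 and a methyl on quaternary C10. This is the pattern of 2-methoxy-5-methyl-1,4-benzoquinone, used as dienophile at its methyl-bearing C10=C5 alkene.
- Forward order: ring A is bought as the quinone; ring B is closed in one cycloaddition with a 2-silyloxydiene that already carries C11–C12; ring A is then edited (C15 onto C4, C1 deoxygenated by reduction and enol-ether transposition, C1=C2 hydrogenated); the acrylate is built last.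
- Stereochemistry: C10 from the chiral titanium Lewis acid in the cycloaddition; C7 by equilibration next to the C8 ketone (equatorial arm); C3 and C8 by hydride addition from the face opposite the C10 methyl.

Key step: step 4

Numbering: eudesmane numbering is used for all bicyclic compounds (ring A = C1–C5 and C10; ring B = C5–C10; C14 = methyl on C10; C15 = methyl on C4; C11, C12, C13 = branch on C7). "13-Nor" and "13,15-dinor" mark compounds that still lack these carbons; β is the face of the C10 methyl. The C10 descriptor switches between R and S only because CIP priorities change; the centre is never touched after step 4. TBS = tert-butyldimethylsilyl, TBDPS = tert-butyldiphenylsilyl.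

Assumption: the (R,R)-TADDOL titanium complex is taken to lead to the (10R) adduct; if the sense of induction is the opposite, the (S,S)-ligand is used. The quinone is treated as a catalogue compound.

**Route**

Step 1
Reactants: 1 5-hydroxypentan-2-one
Product: 2 5-(TBDPSO)pentan-2-one
Conditions: TBDPSCl, imidazole, DMF, 0 °C → rt
Reagents that add atoms: tert-butyl(chloro)diphenylsilane, CC(C)(C)[Si](Cl)(c1ccccc1)c1ccccc1
Why: Imidazole-promoted silylation of a primary alcohol (silyl ether protection) is routine, draws the hydroxy ketone out of its cyclic hemiketal form and gives an ether that should outlast the later aqueous acid step; no stereocentre is formed.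

Step 2
Reactants: 2 5-(TBDPSO)pentan-2-one
Product: 3 5-(TBDPSO)-3-methylidenepentan-2-one
Conditions: (CH2O)n, i-Pr2NH·TFA (1 equiv), TFA (10 mol%), THF, reflux
Reagents that add atoms: formaldehyde (used as paraformaldehyde), C=O
Why: A Mannich-type α-methylenation with an ammonium trifluoroacetate proceeds through the more substituted enol of a methyl ketone, so the methylene should be placed on C3 and not on the methyl group, and loss of the amine gives the enone.

Step 3
Reactants: 3 5-(TBDPSO)-3-methylidenepentan-2-one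
Product: 4 2-(TBSO)-3-[2-(TBDPSO)ethyl]buta-1,3-diene
Conditions: TBSOTf, Et3N, CH2Cl2, 0 °C
Reagents that add atoms: tert-butyldimethylsilyl trifluoromethanesulfonate, CC(C)(C)[Si](C)(C)OS(=O)(=O)C(F)(F)F
Why: Soft enolisation with a silyl triflate and a tertiary amine (silyl enol ether formation) can only remove a proton from the methyl group of this α-substituted methyl vinyl ketone and so should give the 2-silyloxy-1,3-diene.

Step 4
Reactants: 4 2-(TBSO)-3-[2-(TBDPSO)ethyl]buta-1,3-diene; 5 2-methoxy-5-methyl-1,4-benzoquinone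
Product: 6 (5S,10R)-8-(TBSO)-12-(TBDPSO)-3-methoxy-13,15-dinoreudesma-2,7-diene-1,4-dione (cis-fused, H-5 and C10 methyl both β)
Conditions: TiCl2(Oi-Pr)2 (20 mol%), (R,R)-TADDOL (22 mol%), 4 Å MS, toluene, −78 → −30 °C
Reagents that add atoms: none
Why: The titanium(IV) TADDOLate binds quinone 5 in two-point fashion through the C4 carbonyl and the neighbouring methoxy oxygen, which lowers the LUMO of the C10=C5 alkene and makes C10, the carbon β to the chelated carbonyl, its most electrophilic position, while the silyl enol ether terminus C9 is the most nucleophilic carbon of diene 4; a concerted, asynchronous [4+2] cycloaddition should therefore form C9–C10 slightly ahead of C5–C6. The closest known reaction type is the chiral titanium Lewis acid promoted Diels–Alder reaction of 2-alkoxy-1,4-benzoquinones with simple dienes, together with catalytic asymmetric quinone cycloadditions of 2-silyloxydienes. Ring B closes as a six-membered carbocycle by suprafacial addition of both diene termini to one face of the quinone alkene, which by itself makes the C10 methyl and H-5 cis. The absolute configuration at C10, and with it at the temporary C5 centre, is controlled by the TADDOL ligand, whose aryl groups shield one face of the chelated dienophile. Three selectivities are needed: reaction at the methyl-bearing alkene is secured by the vinylogous-ester deactivation of C2=C3, the C9-to-C10 orientation by the match between chelation-induced polarisation and the 2-silyloxy group, and the enantioface by the ligand. The quaternary C10 also keeps the adduct from aromatising, so the enedione should survive to the next step.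

Step 5
Reactants: 6 (5S,10R)-8-(TBSO)-12-(TBDPSO)-3-methoxy-13,15-dinoreudesma-2,7-diene-1,4-dione
Product: 8 (10R)-8-(TBSO)-12-(TBDPSO)-3-methoxy-1-oxo-13,15-dinoreudesma-2,4,7-trien-4-yl trifluoromethanesulfonate, via potassium enolate 7 (not isolated)
Conditions: KHMDS, THF, −78 °C; then PhNTf2, −78 → 0 °C
Reagents that add atoms: N-phenylbis(trifluoromethanesulfonimide), O=S(=O)(N(c1ccccc1)S(=O)(=O)C(F)(F)F)C(F)(F)F
Why: H-5 is the only enolisable hydrogen of 6, so KHMDS should give a single cross-conjugated enolate that PhNTf2 sulfonylates on oxygen (enol triflate formation); the temporary C5 centre is erased as planned and C10, having no α-hydrogen, cannot epimerise.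

Step 6
Reactants: 8 (10R)-8-(TBSO)-12-(TBDPSO)-3-methoxy-1-oxo-13,15-dinoreudesma-2,4,7-trien-4-yl trifluoromethanesulfonate
Product: 9 (10R)-8-(TBSO)-12-(TBDPSO)-3-methoxy-13-noreudesma-2,4,7-trien-1-one
Conditions: MeZnCl, Pd(PPh3)4 (5 mol%), THF, rt → 50 °C
Reagents that add atoms: methylzinc chloride, C[Zn]Cl
Why: Negishi cross-coupling (oxidative addition of Pd(0) into the alkenyl C–OTf bond, transmetalation, reductive elimination) should place C15 on C4 with the C4=C5 position fixed by the triflate, and the organozinc reagent does not attack the vinylogous-ester carbonyl or the silyl groups.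

Step 7
Reactants: 9 (10R)-8-(TBSO)-12-(TBDPSO)-3-methoxy-13-noreudesma-2,4,7-trien-1-one
Product: 12 (7R,10S)-12-(TBDPSO)-13-noreudesma-1,4-diene-3,8-dione (7β arm, 10β methyl), via allylic alcohol 10 (not isolated), via dienone silyl enol ether 11 (not isolated)
Conditions: DIBAL-H, CH2Cl2, −78 °C; then 1 M HCl, THF, 0 °C → rt (stirred until C7 has equilibrated)
Reagents that add atoms: water, O
Why: DIBAL-H reduces the vinylogous-ester carbonyl at C1 in 1,2-fashion and aqueous acid then ionises the doubly allylic C1 alcohol, hydrolyses the methyl enol ether to the C3 ketone (Stork–Danheiser transposition) and cleaves the silyl enol ether to the C8 ketone, the new C7 centre being set by axial protonation on the α face and by acid-mediated equilibration to the equatorial 7β arm.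

Step 8
Reactants: 12 (7R,10S)-12-(TBDPSO)-13-noreudesma-1,4-diene-3,8-dione
Product: 13 (7R,10R)-12-(TBDPSO)-13-noreudesm-4-ene-3,8-dione
Conditions: H2 (1 atm), RhCl(PPh3)3 (10 mol%), benzene/EtOH, rt
Reagents that add atoms: none
Why: Homogeneous hydrogenation with Wilkinson's catalyst saturates the disubstituted C1=C2 bond of a cross-conjugated 1,4-dien-3-one and should leave the tetrasubstituted C4=C5 bond and both ketones untouched, as is established for 4-methyl-1,4-dien-3-ones of the santonin type.

Step 9
Reactants: 13 (7R,10R)-12-(TBDPSO)-13-noreudesm-4-ene-3,8-dione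
Product: 14 (3S,7R,8R,10R)-12-(TBDPSO)-13-noreudesm-4-ene-3,8-diol (3β,8β-diol)
Conditions: NaBH4, CeCl3·7H2O, MeOH, −78 → −20 °C
Reagents that add atoms: none
Why: Luche reduction should deliver hydride to C3 in 1,2-fashion along the axial α trajectory of the cyclohexenone half-chair (quasi-equatorial 3β-OH) and to C8 from the equatorial α side because the axial β approach is blocked by the syn-axial C10 methyl (axial 8β-OH, cis to the C7 arm).

Step 10
Reactants: 14 (3S,7R,8R,10R)-12-(TBDPSO)-13-noreudesm-4-ene-3,8-diol
Product: 15 (3S,7R,8R,10R)-12-(TBDPSO)-8-hydroxy-13-noreudesm-4-en-3-yl propanoate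
Conditions: (EtCO)2O (1.1 equiv), pyridine, CH2Cl2, 0 °C
Reagents that add atoms: propanoic anhydride, CCC(=O)OC(=O)CC
Why: Acylation without a nucleophilic catalyst should discriminate the two alcohols (site-selective esterification), since the quasi-equatorial allylic 3β-OH is open whereas the axial 8β-OH is syn-axial to the C10 methyl and flanked by the C7 arm.

Step 11
Reactants: 15 (3S,7R,8R,10R)-12-(TBDPSO)-8-hydroxy-13-noreudesm-4-en-3-yl propanoate
Product: 16 (3S,7R,8R,10R)-8-acetoxy-12-(TBDPSO)-13-noreudesm-4-en-3-yl propanoate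
Conditions: Ac2O, DMAP, Et3N, CH2Cl2, rt
Reagents that add atoms: acetic anhydride, CC(=O)OC(C)=O
Why: DMAP-catalysed acyl transfer is strong enough to esterify the remaining hindered axial alcohol, with retention because the C8–O bond is not broken.

Step 12
Reactants: 16 (3S,7R,8R,10R)-8-acetoxy-12-(TBDPSO)-13-noreudesm-4-en-3-yl propanoate
Product: 17 (3S,7R,8R,10R)-8-acetoxy-12-hydroxy-13-noreudesm-4-en-3-yl propanoate
Conditions: HF·pyridine, pyridine, THF, 0 °C → rt
Reagents that add atoms: none
Why: Fluoride cleaves the Si–O bond of the primary TBDPS ether (desilylation), and the pyridine-buffered reagent is not basic, so neither ester should be cleaved or migrate.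

Step 13
Reactants: 17 (3S,7R,8R,10R)-8-acetoxy-12-hydroxy-13-noreudesm-4-en-3-yl propanoate
Product: 18 (3S,7R,8R,10R)-8-acetoxy-12-oxo-13-noreudesm-4-en-3-yl propanoate
Conditions: Dess–Martin periodinane, CH2Cl2, 0 °C → rt
Reagents that add atoms: none
Why: Dess–Martin oxidation converts the primary alcohol into the aldehyde under near-neutral conditions, without over-oxidation and without effect on the esters or the tetrasubstituted alkene.

Step 14
Reactants: 18 (3S,7R,8R,10R)-8-acetoxy-12-oxo-13-noreudesm-4-en-3-yl propanoate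
Product: 19 (3S,7R,8R,10R)-8-acetoxy-12-oxoeudesma-4,11(13)-dien-3-yl propanoate
Conditions: 37% aq. CH2O, pyrrolidine (10 mol%), EtCO2H (10 mol%), i-PrOH, 45 °C
Reagents that add atoms: formaldehyde, C=O
Why: Amine-catalysed α-methylenation of an aldehyde (enamine formation, Mannich addition, β-elimination of the amine) should introduce C13 on C11 under weakly acidic conditions that leave both esters and C7 intact, the α-branched acrolein formed being a poor partner for further iminium chemistry.

Step 15
Reactants: 19 (3S,7R,8R,10R)-8-acetoxy-12-oxoeudesma-4,11(13)-dien-3-yl propanoate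
Product: 20 (3S,7R,8R,10R)-8-acetoxy-3-(propanoyloxy)eudesma-4,11(13)-dien-12-oic acid
Conditions: NaClO2, NaH2PO4, 2-methyl-2-butene, t-BuOH/H2O, 0 °C → rt
Reagents that add atoms: sodium chlorite, [Na+].[O-]Cl=O
Why: Pinnick oxidation is the standard way from an α-substituted acrolein to the acrylic acid, and excess 2-methyl-2-butene removes hypochlorous acid before it can attack the C4=C5 or C11=C13 alkenes.

Step 16
Reactants: 20 (3S,7R,8R,10R)-8-acetoxy-3-(propanoyloxy)eudesma-4,11(13)-dien-12-oic acid
Product: 21 methyl (3S,7R,8R,10R)-8-acetoxy-3-(propanoyloxy)eudesma-4,11(13)-dien-12-oate (CNP0198123.1)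
Conditions: MeI, K2CO3, DMF, 0 °C → rt
Reagents that add atoms: iodomethane, CI
Why: SN2 O-alkylation of the carboxylate under mild carbonate conditions should give the methyl ester without the transesterification an alcoholic medium could cause and without a dipolar reagent that might add to the acrylate.

**Compound list**

1 | 5-hydroxypentan-2-one | CC(=O)CCCO | starting material
2 | 5-[(tert-butyldiphenylsilyl)oxy]pentan-2-one | CC(=O)CCCO[Si](c1ccccc1)(c1ccccc1)C(C)(C)C | intermediate
3 | 5-[(tert-butyldiphenylsilyl)oxy]-3-methylidenepentan-2-one | CC(=O)C(=C)CCO[Si](c1ccccc1)(c1ccccc1)C(C)(C)C | intermediate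
4 | 2-[(tert-butyldimethylsilyl)oxy]-3-{2-[(tert-butyldiphenylsilyl)oxy]ethyl}buta-1,3-diene | C=C(CCO[Si](c1ccccc1)(c1ccccc1)C(C)(C)C)C(=C)O[Si](C)(C)C(C)(C)C | intermediate
5 | 2-methoxy-5-methyl-1,4-benzoquinone | COC1=CC(=O)C(C)=CC1=O | starting material
6 | (5S,10R)-8-(TBSO)-12-(TBDPSO)-3-methoxy-13,15-dinoreudesma-2,7-diene-1,4-dione, i.e. (4aR,8aS)-6-[(tert-butyldimethylsilyl)oxy]-7-{2-[(tert-butyldiphenylsilyl)oxy]ethyl}-2-methoxy-4a-methyl-4a,5,8,8a-tetrahydronaphthalene-1,4-dione | COC1=CC(=O)[C@]2(C)CC(O[Si](C)(C)C(C)(C)C)=C(CCO[Si](c3ccccc3)(c3ccccc3)C(C)(C)C)C[C@@H]2C1=O | intermediate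
7 | potassium (10R)-8-(TBSO)-12-(TBDPSO)-3-methoxy-1-oxo-13,15-dinoreudesma-2,4,7-trien-4-olate | COC1=CC(=O)[C@]2(C)CC(O[Si](C)(C)C(C)(C)C)=C(CCO[Si](c3ccccc3)(c3ccccc3)C(C)(C)C)CC2=C1[O-].[K+] | intermediate
8 | (10R)-8-(TBSO)-12-(TBDPSO)-3-methoxy-1-oxo-13,15-dinoreudesma-2,4,7-trien-4-yl trifluoromethanesulfonate | COC1=CC(=O)[C@]2(C)CC(O[Si](C)(C)C(C)(C)C)=C(CCO[Si](c3ccccc3)(c3ccccc3)C(C)(C)C)CC2=C1OS(=O)(=O)C(F)(F)F | intermediate
9 | (10R)-8-(TBSO)-12-(TBDPSO)-3-methoxy-13-noreudesma-2,4,7-trien-1-one | COC1=CC(=O)[C@]2(C)CC(O[Si](C)(C)C(C)(C)C)=C(CCO[Si](c3ccccc3)(c3ccccc3)C(C)(C)C)CC2=C1C | intermediate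
10 | (10R)-8-(TBSO)-12-(TBDPSO)-3-methoxy-13-noreudesma-2,4,7-trien-1-ol (mixture of C1 epimers) | COC1=CC(O)[C@]2(C)CC(O[Si](C)(C)C(C)(C)C)=C(CCO[Si](c3ccccc3)(c3ccccc3)C(C)(C)C)CC2=C1C | intermediate
11 | (10S)-8-(TBSO)-12-(TBDPSO)-13-noreudesma-1,4,7-trien-3-one | CC(C)(C)[Si](C)(C)OC1=C(CCO[Si](c2ccccc2)(c2ccccc2)C(C)(C)C)CC2=C(C)C(=O)C=C[C@]2(C)C1 | intermediate
12 | (7R,10S)-12-(TBDPSO)-13-noreudesma-1,4-diene-3,8-dione | CC(C)(C)[Si](OCC[C@H]1CC2=C(C)C(=O)C=C[C@]2(C)CC1=O)(c1ccccc1)c1ccccc1 | intermediate
13 | (7R,10R)-12-(TBDPSO)-13-noreudesm-4-ene-3,8-dione | CC(C)(C)[Si](OCC[C@H]1CC2=C(C)C(=O)CC[C@]2(C)CC1=O)(c1ccccc1)c1ccccc1 | intermediate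
14 | (3S,7R,8R,10R)-12-(TBDPSO)-13-noreudesm-4-ene-3,8-diol | CC(C)(C)[Si](OCC[C@H]1CC2=C(C)[C@@H](O)CC[C@]2(C)C[C@H]1O)(c1ccccc1)c1ccccc1 | intermediate
15 | (3S,7R,8R,10R)-12-(TBDPSO)-8-hydroxy-13-noreudesm-4-en-3-yl propanoate | CC(C)(C)[Si](OCC[C@H]1CC2=C(C)[C@@H](OC(=O)CC)CC[C@]2(C)C[C@H]1O)(c1ccccc1)c1ccccc1 | intermediate
16 | (3S,7R,8R,10R)-8-acetoxy-12-(TBDPSO)-13-noreudesm-4-en-3-yl propanoate | CC(C)(C)[Si](OCC[C@H]1CC2=C(C)[C@@H](OC(=O)CC)CC[C@]2(C)C[C@H]1OC(C)=O)(c1ccccc1)c1ccccc1 | intermediate
17 | (3S,7R,8R,10R)-8-acetoxy-12-hydroxy-13-noreudesm-4-en-3-yl propanoate | OCC[C@H]1CC2=C(C)[C@@H](OC(=O)CC)CC[C@]2(C)C[C@H]1OC(C)=O | intermediate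
18 | (3S,7R,8R,10R)-8-acetoxy-12-oxo-13-noreudesm-4-en-3-yl propanoate | O=CC[C@H]1CC2=C(C)[C@@H](OC(=O)CC)CC[C@]2(C)C[C@H]1OC(C)=O | intermediate
19 | (3S,7R,8R,10R)-8-acetoxy-12-oxoeudesma-4,11(13)-dien-3-yl propanoate | C=C(C=O)[C@H]1CC2=C(C)[C@@H](OC(=O)CC)CC[C@]2(C)C[C@H]1OC(C)=O | intermediate
20 | (3S,7R,8R,10R)-8-acetoxy-3-(propanoyloxy)eudesma-4,11(13)-dien-12-oic acid | C=C(C(=O)O)[C@H]1CC2=C(C)[C@@H](OC(=O)CC)CC[C@]2(C)C[C@H]1OC(C)=O | intermediate
21 | methyl (3S,7R,8R,10R)-8-acetoxy-3-(propanoyloxy)eudesma-4,11(13)-dien-12-oate, i.e. methyl 2-[(2R,3R,4aR,7S)-3-acetoxy-4a,8-dimethyl-7-(propanoyloxy)-1,2,3,4,4a,5,6,7-octahydronaphthalen-2-yl]prop-2-enoate | C=C(C(=O)OC)[C@H]1CC2=C(C)[C@@H](OC(=O)CC)CC[C@]2(C)C[C@H]1OC(C)=O | target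

**Count and risks**

Total step count: 16. Longest linear sequence: 16 steps (1 → 21; quinone 5 enters at step 4).

Steps most likely to fail:

Step 4. The titanium catalyst may be held back by the chelating product, the silyl enol ether may react stepwise and stop after the first bond, or the facial selectivity may be poor. The fallback gives up absolute control in the bond-forming event but keeps the same two bonds. It sets out from 4 and 5, which are heated without Lewis acid (toluene, 60 °C, BHT). The same orientation is expected because the C4 carbonyl, not being part of the vinylogous ester, is the stronger acceptor. This should give the racemic cis adduct F1. Its enantiomers are separated by preparative chromatography on a chiral stationary phase (amylose carbamate, supercritical CO2/i-PrOH). The (5S,10R) enantiomer is 6, where the route is rejoined before step 5.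

Step 5. Deprotonation at C5 of the strained cis-fused enedione may lead to decomposition of the enolate or to sulfonylation at carbon. The fallback brings in C15 by carbonyl addition instead of cross-coupling. It sets out from 6: MeMgBr with CeCl3 (THF, −78 °C) should add to the more electrophilic C4 ketone, the C1 carbonyl being a vinylogous ester next to quaternary C10, to give the tertiary carbinol F2. Dehydration with SOCl2/pyridine (CH2Cl2, −20 °C) towards C5 should then give dienone 9, where the route is rejoined before step 7.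

Step 9. Hydride addition to the C3 carbonyl may show poor facial selectivity, so that the 3α-alcohol is formed alongside or instead of the 3β-alcohol.

**Further compounds**

F1 | step 4 | racemic cis adduct, 1:1 mixture of 6 and its (5R,10S) enantiomer | COC1=CC(=O)[C@]2(C)CC(O[Si](C)(C)C(C)(C)C)=C(CCO[Si](c3ccccc3)(c3ccccc3)C(C)(C)C)C[C@@H]2C1=O.COC1=CC(=O)[C@@]2(C)CC(O[Si](C)(C)C(C)(C)C)=C(CCO[Si](c3ccccc3)(c3ccccc3)C(C)(C)C)C[C@H]2C1=O
F2 | step 5 | (5S,10R)-8-(TBSO)-12-(TBDPSO)-4-hydroxy-3-methoxy-13-noreudesma-2,7-dien-1-one (C4 configuration not defined) | COC1=CC(=O)[C@]2(C)CC(O[Si](C)(C)C(C)(C)C)=C(CCO[Si](c3ccccc3)(c3ccccc3)C(C)(C)C)C[C@@H]2C1(C)O
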